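Fitting a time constant to a dissolving solid is the trap here. In Tuesday's run the solid falls from 87.9 % to 48.1 % of the charge in 3.33 h, then to 9.9 % in the next 4.00 h. It keeps close to a straight line that reaches zero, where an exponential would flatten.

| flask | solid substrate | partner | remark | time |
|---|---|---|---|---|
| Saturday's | 20 mM | 12 mM | run made earlier |  |
| Thursday's | 20 mM | 26 mM | run made earlier |  |
| Tuesday's | 20 mM | 51 mM | run made earlier |  |
| beta | 20 mM | 30.0 mM |  | 15 h |
| delta | 20 mM | 16.0 mM |  | 15 h |
| theta | 20 mM | 50.0 mM |  | 15 h |

| run | time / h | other mono adduct / % | first product / % | solid substrate / % |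
|---|---|---|---|---|
| Saturday's | 0.667 | 0.1 | 0.7 | 88.3 |
| Saturday's | 1.00 | 1.0 | 1.1 | 83.8 |
| Saturday's | 2.00 | 2.0 | 2.7 | 77.7 |
| Saturday's | 4.00 | 6.0 | 4.1 | 69.0 |
| Saturday's | 8.00 | 11.0 | 7.1 | 56.3 |
| Thursday's | 1.50 | 3.8 | 3.5 | 78.8 |
| Thursday's | 3.00 | 8.0 | 6.6 | 67.0 |
| Thursday's | 5.00 | 13.5 | 9.9 | 53.5 |
| Thursday's | 6.00 | 15.0 | 12.2 | 47.2 |
| Thursday's | 8.00 | 19.0 | 14.0 | 36.0 |
| Tuesday's | 0.667 | 1.9 | 2.8 | 87.9 |
| Tuesday's | 2.00 | 7.5 | 7.7 | 70.6 |
| Tuesday's | 4.00 | 15.6 | 14.2 | 48.1 |
| Tuesday's | 5.00 | 18.1 | 17.9 | 38.9 |
| Tuesday's | 8.00 | 25.0 | 24.8 | 9.9 |

(readings scatter by 0.5 percentage points)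

- which of these holds the largest part of the solid substrate at the end of beta (double product / solid substrate / first product / other mono adduct)
- which of these holds the largest part of the solid substrate at the end of delta (double product / solid substrate / first product / other mono adduct)
- which of these holds the largest part of the solid substrate at the end of theta (double product / solid substrate / first product / other mono adduct)
- how much other mono adduct is there at the end of theta, in percent of the solid substrate charged

- solid, in amounts per volume of the solution: solid substrate
- at the start none of the solid substrate is in solution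

The first instants of Tuesday's run show a reservoir: at 0.667 h the solid has lost 12.1 % of the charge, more than the 4.70 % held by the two mono adducts, so dissolved matter comes before products. In the middle the solid falls by about 0.106 h⁻¹ as a fraction of the charge, while other mono adduct and first product rise side by side, 15.6 % and 14.2 % at 4.00 h. At 8.00 h the readings leave 40.3 % of the charge unread, in forms that these columns do not show.

The last solid reading divided by that fall, added to the time of the reading, gives 8.93 h. This is the clearing time, the moment the solid ends and partner works on the monos with the solid's supply over. Theta, at 50.0 mM of partner against Tuesday's 51 mM, is taken to clear then, leaving a window of 6.07 h. Thursday's run gives 13.5 h for beta, leaving about 1.53 h. Saturday's gives 20.9 h, later than 15 h, which points to solid left in delta. Theta's window is longer than beta's, so this reckoning expects double product to lead in theta and other mono adduct to lead in beta, where Thursday's run ended with other mono adduct at 19.0 % over first product at 14.0 %.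

The forecast differs on beta. It says double product for beta, calling it “a near tie; I lean to double product”, solid substrate for delta, double product for theta, and 23 % of other mono adduct in theta, within 17 % to 29 %.

The flasks give other mono adduct in beta, solid substrate in delta, double product in theta, and 21.3 % of other mono adduct in theta.

    starting material + first product → side product (k = 0.00573 M⁻¹ s⁻¹)
    starting material + partner → first product + by-product (k = 0.00373 M⁻¹ s⁻¹)
    starting material + partner → other mono adduct + by-product (k = 0.00445 M⁻¹ s⁻¹)
    partner ⇌ dormant form (K = 0.739, k = 1.34 × 10⁻⁴ s⁻¹)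
    solid substrate ⇌ starting material, rate k5*(cs5 - [starting material]) while solid is left; crystals form when [starting material] > cs5 (solubility = 4.40 mM, k = 3.16 × 10⁻⁴ s⁻¹)
    partner + first product → double product + by-product (k = 2.94 × 10⁻⁴ M⁻¹ s⁻¹)
    partner + other mono adduct → double product + by-product (k = 0.00143 M⁻¹ s⁻¹)

With partner held at its amount at 15.0 h, 29.0 % of the charge in theta and 21.6 % in beta, the turning of other mono adduct into double product has a half-life of 9.29 h in theta and 20.8 h in beta, so theta's window of 6.07 h spans 0.653 of its half-life, more than the 0.0736 spanned by beta's 1.53 h. Theta's solid stands at 15.2 % at 7.50 h, against 15.2 % from Tuesday's line, and theta ends with double product at 32.8 % over other mono adduct at 21.3 %, while beta, its solid at 0 %, ends with other mono adduct at 28.0 % over double product at 15.3 %.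

(Readings and results are calculated for an exercise; scatter was added.)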